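## The problem

Compound 26 is an 11-membered carbocycle of the humulane type. With the ring numbered C1 (CH–O-vanilloyl), C2 (CH2), C3=C4(CH3), C5–C7 (CH2), C8 (C(CH3)2), C9 (CH–OAc) and C10=C11(CH3), it holds an E trisubstituted alkene, a ring-Z trisubstituted alkene, a quaternary carbon and two allylic carbinol esters, 1S and 9R. No ring fusion helps the closure. A medium ring has to be closed from an open chain, so the closing bond should create no stereocentre and have its alkene geometry fixed beforehand. The two stereocentres lie 1,4 to each other across the Z alkene. In the open chain the C1 oxygen can dictate the geometry of C10=C11, but it cannot be trusted to set C9, which needs a reagent of its own. The two oxygens must carry different acyl groups, and their surroundings differ usefully: C9 is neopentyl, C1 is not. Both esters are allylic and would be ionised by zerovalent palladium or acid. A monoester of the Z-ene-1,4-diol can pass its acyl group across, and β,γ-unsaturated carbonyl or Z-enone intermediates can slip into conjugation, so acylations must be late and mild. The enabling feature is the unit O–C9–C10=C11(CH3)–C1–O, a Z 2-ene-1,4-diol with its methyl on the alkene carbon next to C1. This is the imprint of an alkoxide-directed anti addition of CH3–Mg across a C1 propargylic alkyne, followed by capture of the C10–Mg bond by a C9 aldehyde.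

## Retrosynthesis

**Acyl groups (26 ⇒ 25 ⇒ 21 + 24; 21 ⇒ 20 ⇒ 19).** The phenol silyl ether, the C1–O aroyl bond and the C9–O acetyl bond are cut first. Allylic esters cannot pass a palladium-mediated ring closure, so they go on last. The order is fixed by protecting groups and not by selectivity: macrocycle 19 has C9–OH free and C1–O silylated, giving acetate 20, then C1 alcohol 21, then vanillate 25. Acid 24 comes from vanillic acid 22 through silyl ester 23. The forward steps must be mild enough not to move an acyl group across the Z-ene-1,4-diol.

**Ring bond C4–C5 (19 ⇒ 17).** This is the only ring bond that joins an sp2 to an sp3 carbon without touching a stereocentre. Cutting it leaves an E alkenyl bromide and a terminal alkene, both of which come with the building blocks at no cost. Closing at C9–C10 or C1–C2 instead would form a stereocentre during a medium-ring closure. Seco compound 17 is an open chain with all stereochemistry in place. The forward step is a B-alkyl Suzuki–Miyaura macrocyclisation through borane 18 at high dilution with retention of the E geometry.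

**Configuration at C9 (17 ⇒ 16 ⇒ 15 ⇒ 14).** The C9 carbinol is traced to enone 16 and a reagent-controlled reduction, and 16 to the C1 silyl ether 15 of diol 14. The neopentyl C9–OH is the slower of the two to silylate, so C1 is masked selectively. The enone must be passed with C1 protected, because a free Z γ-hydroxy enone would close to a furan precursor. This pair of steps makes the route independent of the face selectivity of the C9–C10 bond formation.

**Three-component cut (14 ⇒ 10 + 11 + 12).** Cutting C11–CH3 and C9–C10 reduces the whole Z-enediol to alkynol 10, methylmagnesium bromide 11 and aldehyde 12. This beats a stepwise construction of the trisubstituted Z alkene (olefination or alkenyl halide chemistry), because the C1 alkoxide itself enforces both regiochemistry and anti addition through chelate 13. The precursors are a seven-carbon alkynol with one stereocentre and a commercial, non-enolisable aldehyde. The forward reaction must tolerate an alkenyl bromide, a terminal alkyne C–H and a terminal alkene.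

**Alkynol (10 ⇒ 9 ⇒ 8 ⇒ 7 ⇒ 4 + 5; 4 ⇒ 3 ⇒ 1).** C1 is set by asymmetric transfer hydrogenation of silyl ynone 8, the most reliable catalytic route to a propargylic carbinol. Ynone 8 comes from racemic adduct 7 of aldehyde 4 and the acetylide 6 of ethynyltrimethylsilane 5. The E alkenyl bromide is made at the outset from pent-3-yn-1-ol 1 by hydrozirconation–bromination through 2, then oxidation of 3. The forward steps must keep the β,γ-alkene out of conjugation.

## Roads not taken

**Alternative 1:** cut at C5–C6. A phenylsulfonyl group on C6 is deprotonated with KN(SiMe3)2 at high dilution and the carbanion displaces an allylic bromide on C5, giving macrocyclic sulfone A1 as both C6 epimers; the sulfone is then removed reductively.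
- Merits: a reactive carbanion meets a reactive allylic electrophile, a dependable kind of medium-ring closure that needs no transition metal.
- Weak points: two activating groups must be installed and one removed. The desulfonylation would be run next to two allylic C–O bonds. The allylic bromide can react at its far terminus or lose its E geometry. The cut says nothing about how the Z-enediol is made.
- Comparison: as a ring closure it is probably at least as reliable as step 11, and that is conceded. The chosen plan sets against it that its closing groups (a bromide from step 1, a terminal alkene from 12) cost no steps and nothing has to be excised afterwards.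

**Alternative 2:** cut at the C10=C11 alkene. The C1 oxygen (carbon bearing isopropenyl) and the C9 oxygen (carbon bearing vinyl) are tied through a diisopropylsilylene bridge. The second-generation Grubbs catalyst RuCl2(=CHPh)(H2IMes)(PCy3) then closes the seven-membered silaketal A2, in which the alkene can only be Z.
- Merits: the geometry is guaranteed by ring size, and both carbinols are made separately under reagent control. On the C9 question this road is better than the chosen one.
- Weak points: the metathesis must form a trisubstituted alkene beside a neopentyl centre. The unsymmetrical silaketal needs two controlled silylations. A2 is 1R by design, so a Mitsunobu inversion on a hindered allylic alcohol is still owed. The carbocycle is still unclosed and carries a sulfone and an allylic chloride for a later alkylation and desulfonylation.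
- Comparison: the chosen plan pays two steps (9 and 10) for C9. In return it forms C11–CH3, C9–C10 and the Z geometry in one operation, with C1 already in its final configuration.

**Alternative 3:** cut at C4–C5 as the strategic step. 9-BBN hydroborates the terminal C5=C6 alkene, and PdCl2(dppf) with AsPh3 and Cs2CO3 couples the borane with the C4 alkenyl bromide at high dilution, giving the macrocyclic bis-silyl ether A3.
- Merits: mild, geometry-retentive, no activating group to remove.
- Weak points: the entropy and strain of an 11-membered ring, and it leaves the assembly of the Z-enediol chain open, which is the harder half of the problem.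
- Comparison: this is the same closure as step 11, so the two plans differ in emphasis and not in kind. In one respect A3 is better: with both oxygens silylated, 9-BBN meets no free hydroxyl and the two oxygens can be unveiled in either order. The chosen route (17 to 19 with C9–OH free) sets two fewer protecting-group operations against that, and answers the question of chain assembly with step 7.

Key step: step 7

Assumption: the face of aldehyde 12 attacked in step 7 is not taken to be controlled. 14 denotes the 5R (ring C9 R) diol; the 5S epimer that may form with it is not separated, 15 stands for both C5 epimers, and the two converge at enone 16.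

## Route

Step 1
Reactants: 1 pent-3-yn-1-ol
Product: 3 (3E)-4-bromopent-3-en-1-ol, via O-zirconated alkenylzirconocene chloride 2 (not isolated)
Conditions: Cp2Zr(H)Cl (2.5 equiv), THF, rt to 40 °C; then NBS, 0 °C
Reagents that add atoms: N-bromosuccinimide, O=C1CCC(=O)N1Br
Why: Hydrozirconation–bromination: one equivalent of Cp2Zr(H)Cl converts the hydroxyl into its zirconium alkoxide, a second adds H–Zr syn across the alkyne and the excess equilibrates zirconium to the less hindered, methyl-bearing carbon; NBS cleaves C–Zr with retention, giving the E alkenyl bromide.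

Step 2
Reactants: 3 (3E)-4-bromopent-3-en-1-ol
Product: 4 (3E)-4-bromopent-3-enal
Conditions: Dess–Martin periodinane, NaHCO3, CH2Cl2, 0 °C; used at once without chromatography
Reagents that add atoms: none
Why: Dess–Martin oxidation under buffered, non-basic conditions is the usual way to reach a β,γ-unsaturated aldehyde without moving the alkene into conjugation.

Step 3
Reactants: 4 (3E)-4-bromopent-3-enal; 5 ethynyltrimethylsilane
Product: 7 rac-(5E)-6-bromo-1-(trimethylsilyl)hept-5-en-1-yn-3-ol, via lithium (trimethylsilyl)acetylide 6 (not isolated)
Conditions: 5, n-BuLi, THF, −78 °C; then 4, −78 °C; aq NH4Cl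
Reagents that add atoms: none
Why: 1,2-Addition of a lithium acetylide to an aldehyde; at −78 °C the weakly basic acetylide should add faster than it enolises the aldehyde, and the racemic carbinol is oxidised in the next step.

Step 4
Reactants: 7 rac-(5E)-6-bromo-1-(trimethylsilyl)hept-5-en-1-yn-3-ol
Product: 8 (5E)-6-bromo-1-(trimethylsilyl)hept-5-en-1-yn-3-one
Conditions: Dess–Martin periodinane, NaHCO3, CH2Cl2, 0 °C
Reagents that add atoms: none
Why: Dess–Martin oxidation of a propargylic alcohol to the ynone; the buffered medium should leave the doubly activated C4 methylene and the E alkene in place.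

Step 5
Reactants: 8 (5E)-6-bromo-1-(trimethylsilyl)hept-5-en-1-yn-3-one
Product: 9 (3S,5E)-6-bromo-1-(trimethylsilyl)hept-5-en-1-yn-3-ol
Conditions: Ru[(S,S)-TsDPEN](p-cymene) (3 mol%, preformed amido complex), i-PrOH, rt
Reagents that add atoms: none
Why: Noyori asymmetric transfer hydrogenation of an α,β-acetylenic ketone under base-free conditions; the alkynyl group takes the place of the aryl group in the bifunctional transition state, so the (S,S)-catalyst should deliver hydride to give the 3S carbinol, which is ring C1.

Step 6
Reactants: 9 (3S,5E)-6-bromo-1-(trimethylsilyl)hept-5-en-1-yn-3-ol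
Product: 10 (3S,5E)-6-bromohept-5-en-1-yn-3-ol
Conditions: K2CO3 (cat.), MeOH, 0 °C to rt
Reagents that add atoms: none
Why: Methoxide-mediated protodesilylation of the alkynylsilane; neither the carbinol centre nor the alkenyl bromide is affected.

Step 7
Reactants: 10 (3S,5E)-6-bromohept-5-en-1-yn-3-ol; 11 methylmagnesium bromide; 12 2,2-dimethylpent-4-enal
Product: 14 (5R,6Z,8S,10E)-11-bromo-4,4,7-trimethyldodeca-1,6,10-triene-5,8-diol, via oxamagnesacycle 13 (not isolated)
Conditions: 11 (3.5 equiv), CuI (15 mol%), Et2O–THF, 0 °C to rt; then 12 (2.5 equiv), −40 to 0 °C; aq NH4Cl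
Reagents that add atoms: none
Why: Reagent 11 first deprotonates the C1 hydroxyl of 10 with loss of methane; copper-catalysed anti-carbomagnesiation of the magnesium alkoxide, the known reaction type for propargylic alcohols, then places CH3 on the alkyne carbon next to the carbinol (C11) and magnesium on the terminal carbon (C10), held cis to C1 in the five-membered chelate 13. This chelate secures the two selectivities the step needs: the regiochemistry (methyl proximal to oxygen) and the anti sense of addition, which becomes the ring-Z C10=C11 geometry. The alkenyl–magnesium bond then adds with retention at C10 to the non-enolisable aldehyde 12, forming C9–C10, and the surplus of 12 consumes the remaining Grignard reagent. No ring of the target closes; the only ring formed is the transient oxamagnesacycle. The alkenyl bromide and the terminal alkene should be inert to a methyl Grignard reagent with catalytic CuI at or below room temperature, and the C1 stereocentre is not touched. The new C9 stereocentre is under weak 1,4-control from C1 only; a four-centre model with the quaternary group turned away from the chelate even points to 9S. Its configuration is therefore not relied on and is fixed in steps 9 and 10.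

Step 8
Reactants: 14 (5R,6Z,8S,10E)-11-bromo-4,4,7-trimethyldodeca-1,6,10-triene-5,8-diol (as obtained, with its C5 epimer)
Product: 15 (6Z,8S,10E)-11-bromo-8-[(tert-butyldimethylsilyl)oxy]-4,4,7-trimethyldodeca-1,6,10-trien-5-ol, both C5 epimers
Conditions: TBSCl (1.1 equiv), imidazole, DMF, 0 °C
Reagents that add atoms: tert-butyldimethylsilyl chloride, CC(C)(C)[Si](C)(C)Cl
Why: Sterically selective silylation: the C8 (ring C1) hydroxyl is a plain secondary allylic alcohol, whereas the C5 (ring C9) hydroxyl is neopentyl and should react far more slowly with a bulky silyl chloride.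

Step 9
Reactants: 15 (6Z,8S,10E)-11-bromo-8-[(tert-butyldimethylsilyl)oxy]-4,4,7-trimethyldodeca-1,6,10-trien-5-ol, both C5 epimers
Product: 16 (6Z,8S,10E)-11-bromo-8-[(tert-butyldimethylsilyl)oxy]-4,4,7-trimethyldodeca-1,6,10-trien-5-one
Conditions: Dess–Martin periodinane, NaHCO3, CH2Cl2, 0 °C to rt
Reagents that add atoms: none
Why: Dess–Martin oxidation of the allylic alcohol converges both C5 epimers on one enone; the buffered conditions and the silyl ether at ring C1 should prevent Z to E isomerisation and cyclisation onto the carbonyl.

Step 10
Reactants: 16 (6Z,8S,10E)-11-bromo-8-[(tert-butyldimethylsilyl)oxy]-4,4,7-trimethyldodeca-1,6,10-trien-5-one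
Product: 17 (5R,6Z,8S,10E)-11-bromo-8-[(tert-butyldimethylsilyl)oxy]-4,4,7-trimethyldodeca-1,6,10-trien-5-ol
Conditions: (S)-2-methyl-CBS-oxazaborolidine (0.3 equiv), catecholborane (2 equiv), toluene, −78 to −40 °C; MeOH, then aq NaOH wash
Reagents that add atoms: none
Why: Corey–Bakshi–Shibata 1,2-reduction: the ketone binds the ring boron anti to its larger substituent, taken to be the quaternary C4 group, so the (S)-catalyst should give the 5R (ring C9 R) alcohol; catecholborane is used because it leaves the terminal alkene alone at low temperature. The sense of induction is to be confirmed by Mosher ester analysis, and the (R)-catalyst is used if the alkenyl group proves to be the larger one.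

Step 11
Reactants: 17 (5R,6Z,8S,10E)-11-bromo-8-[(tert-butyldimethylsilyl)oxy]-4,4,7-trimethyldodeca-1,6,10-trien-5-ol
Product: 19 (1R,2Z,4S,6E)-4-[(tert-butyldimethylsilyl)oxy]-3,7,11,11-tetramethylcycloundeca-2,6-dien-1-ol, via B-alkyl-9-BBN adduct 18 (not isolated)
Conditions: 9-BBN dimer (excess), THF, rt; then slow addition to PdCl2(dppf) (20 mol%), AsPh3, Cs2CO3, DMF–THF–H2O, 50 °C, ca. 2 mM
Reagents that add atoms: none
Why: B-alkyl Suzuki–Miyaura macrocyclisation: 9-BBN hydroborates only the monosubstituted alkene at its terminal carbon, zerovalent palladium inserts into the alkenyl C–Br bond, and transmetalation from the hydroxyborate followed by reductive elimination forms C4–C5 of the ring with retention of the E geometry. The hindered free hydroxyl and the allylic silyl ether are not substrates for palladium.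

Step 12
Reactants: 19 (1R,2Z,4S,6E)-4-[(tert-butyldimethylsilyl)oxy]-3,7,11,11-tetramethylcycloundeca-2,6-dien-1-ol
Product: 20 (1R,2Z,4S,6E)-4-[(tert-butyldimethylsilyl)oxy]-3,7,11,11-tetramethylcycloundeca-2,6-dien-1-yl acetate
Conditions: Ac2O, DMAP, Et3N, CH2Cl2, rt
Reagents that add atoms: acetic anhydride, CC(=O)OC(C)=O
Why: DMAP-catalysed acetylation of the only free hydroxyl (ring C9), with retention at carbon; the nucleophilic catalyst is needed because the alcohol is neopentyl.

Step 13
Reactants: 20 (1R,2Z,4S,6E)-4-[(tert-butyldimethylsilyl)oxy]-3,7,11,11-tetramethylcycloundeca-2,6-dien-1-yl acetate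
Product: 21 (1R,2Z,4S,6E)-4-hydroxy-3,7,11,11-tetramethylcycloundeca-2,6-dien-1-yl acetate
Conditions: HF·pyridine, pyridine, THF, 0 °C to rt
Reagents that add atoms: none
Why: Fluoride-mediated cleavage of the secondary silyl ether in a pyridine-buffered, weakly acidic medium, in which the allylic acetate should neither ionise nor migrate.

Step 14
Reactants: 22 vanillic acid
Product: 24 4-[(tert-butyldimethylsilyl)oxy]-3-methoxybenzoic acid, via silyl ester 23 (not isolated)
Conditions: TBSCl (2.5 equiv), imidazole, DMF, rt; then AcOH, THF–H2O, rt
Reagents that add atoms: tert-butyldimethylsilyl chloride, CC(C)(C)[Si](C)(C)Cl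
Why: Exhaustive silylation followed by selective hydrolysis of the labile silyl ester; the aryl silyl ether is stable to dilute acetic acid.

Step 15
Reactants: 21 (1R,2Z,4S,6E)-4-hydroxy-3,7,11,11-tetramethylcycloundeca-2,6-dien-1-yl acetate; 24 4-[(tert-butyldimethylsilyl)oxy]-3-methoxybenzoic acid
Product: 25 (1S,2Z,4R,9E)-4-(acetyloxy)-2,5,5,9-tetramethylcycloundeca-2,9-dien-1-yl 4-[(tert-butyldimethylsilyl)oxy]-3-methoxybenzoate
Conditions: EDC·HCl, DMAP, CH2Cl2, 0 °C to rt
Reagents that add atoms: none
Why: Steglich esterification of the one free hydroxyl (ring C1) by the carboxyl-activated acid; acylation at oxygen leaves the 1S centre unchanged, and the masked phenol cannot compete.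

Step 16
Reactants: 25 (1S,2Z,4R,9E)-4-(acetyloxy)-2,5,5,9-tetramethylcycloundeca-2,9-dien-1-yl 4-[(tert-butyldimethylsilyl)oxy]-3-methoxybenzoate
Product: 26 (1S,2Z,4R,9E)-4-(acetyloxy)-2,5,5,9-tetramethylcycloundeca-2,9-dien-1-yl 4-hydroxy-3-methoxybenzoate (the target)
Conditions: Bu4NF, AcOH, THF, 0 °C
Reagents that add atoms: none
Why: Fluoride cleavage of an aryl silyl ether, fast because the phenoxide is stabilised by the para ester; buffering with acetic acid should protect the two esters from basic cleavage or migration.

## Compound list

1 | pent-3-yn-1-ol | CC#CCCO | starting material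
2 | chlorozirconocene alkoxide of (3E)-4-[chlorobis(cyclopentadienyl)zirconio]pent-3-en-1-ol | C/C(=C\CCO[Zr](Cl)(C1C=CC=C1)C1C=CC=C1)[Zr](Cl)(C1C=CC=C1)C1C=CC=C1 | intermediate (not isolated)
3 | (3E)-4-bromopent-3-en-1-ol | C/C(Br)=C\CCO | intermediate
4 | (3E)-4-bromopent-3-enal | C/C(Br)=C\CC=O | intermediate
5 | ethynyltrimethylsilane | C#C[Si](C)(C)C | starting material
6 | lithium (trimethylsilyl)acetylide | [Li]C#C[Si](C)(C)C | intermediate (not isolated)
7 | rac-(5E)-6-bromo-1-(trimethylsilyl)hept-5-en-1-yn-3-ol | C/C(Br)=C\CC(O)C#C[Si](C)(C)C | intermediate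
8 | (5E)-6-bromo-1-(trimethylsilyl)hept-5-en-1-yn-3-one | C/C(Br)=C\CC(=O)C#C[Si](C)(C)C | intermediate
9 | (3S,5E)-6-bromo-1-(trimethylsilyl)hept-5-en-1-yn-3-ol | C[Si](C)(C)C#C[C@@H](O)C/C=C(\C)Br | intermediate
10 | (3S,5E)-6-bromohept-5-en-1-yn-3-ol | C#C[C@@H](O)C/C=C(\C)Br | intermediate
11 | methylmagnesium bromide | C[Mg]Br | starting material
12 | 2,2-dimethylpent-4-enal | C=CCC(C)(C)C=O | starting material
13 | (5S)-5-[(2E)-3-bromobut-2-en-1-yl]-4-methyl-2,5-dihydro-1,2-oxamagnesole (chelated alkenylmagnesium alkoxide) | CC1=C[Mg]O[C@H]1C/C=C(\C)Br | intermediate (not isolated)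
14 | (5R,6Z,8S,10E)-11-bromo-4,4,7-trimethyldodeca-1,6,10-triene-5,8-diol (ring numbering: 1S,9R seco diol) | C=CCC(C)(C)[C@H](O)/C=C(/C)[C@@H](O)C/C=C(\C)Br | intermediate
15 | (6Z,8S,10E)-11-bromo-8-[(tert-butyldimethylsilyl)oxy]-4,4,7-trimethyldodeca-1,6,10-trien-5-ol, both C5 epimers (5R and 5S) | C=CCC(C)(C)C(O)/C=C(/C)[C@@H](O[Si](C)(C)C(C)(C)C)C/C=C(\C)Br | intermediate
16 | (6Z,8S,10E)-11-bromo-8-[(tert-butyldimethylsilyl)oxy]-4,4,7-trimethyldodeca-1,6,10-trien-5-one | C=CCC(C)(C)C(=O)/C=C(/C)[C@@H](O[Si](C)(C)C(C)(C)C)C/C=C(\C)Br | intermediate
17 | (5R,6Z,8S,10E)-11-bromo-8-[(tert-butyldimethylsilyl)oxy]-4,4,7-trimethyldodeca-1,6,10-trien-5-ol | C=CCC(C)(C)[C@H](O)/C=C(/C)[C@@H](O[Si](C)(C)C(C)(C)C)C/C=C(\C)Br | intermediate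
18 | 9-borabicyclo[3.3.1]nonan-9-yl adduct of 17, boron on the former terminal carbon (ring C5) | B1(CCCC(C)(C)[C@H](O)/C=C(/C)[C@@H](O[Si](C)(C)C(C)(C)C)C/C=C(\C)Br)C2CCCC1CCC2 | intermediate (not isolated)
19 | (1R,2Z,4S,6E)-4-[(tert-butyldimethylsilyl)oxy]-3,7,11,11-tetramethylcycloundeca-2,6-dien-1-ol | CC(C)(C)[Si](C)(C)O[C@H]1C/C=C(\C)CCCC(C)(C)[C@H](O)/C=C\1C | intermediate
20 | (1R,2Z,4S,6E)-4-[(tert-butyldimethylsilyl)oxy]-3,7,11,11-tetramethylcycloundeca-2,6-dien-1-yl acetate | CC(C)(C)[Si](C)(C)O[C@H]1C/C=C(\C)CCCC(C)(C)[C@H](OC(C)=O)/C=C\1C | intermediate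
21 | (1R,2Z,4S,6E)-4-hydroxy-3,7,11,11-tetramethylcycloundeca-2,6-dien-1-yl acetate | O[C@H]1C/C=C(\C)CCCC(C)(C)[C@H](OC(C)=O)/C=C\1C | intermediate
22 | vanillic acid (4-hydroxy-3-methoxybenzoic acid) | COc1cc(C(=O)O)ccc1O | starting material
23 | tert-butyldimethylsilyl 4-[(tert-butyldimethylsilyl)oxy]-3-methoxybenzoate | COc1cc(C(=O)O[Si](C)(C)C(C)(C)C)ccc1O[Si](C)(C)C(C)(C)C | intermediate (not isolated)
24 | 4-[(tert-butyldimethylsilyl)oxy]-3-methoxybenzoic acid | COc1cc(C(=O)O)ccc1O[Si](C)(C)C(C)(C)C | intermediate
25 | (1S,2Z,4R,9E)-4-(acetyloxy)-2,5,5,9-tetramethylcycloundeca-2,9-dien-1-yl 4-[(tert-butyldimethylsilyl)oxy]-3-methoxybenzoate | COc1cc(C(=O)O[C@H]2C/C=C(\C)CCCC(C)(C)[C@H](OC(C)=O)/C=C\2C)ccc1O[Si](C)(C)C(C)(C)C | intermediate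
26 | (1S,2Z,4R,9E)-4-(acetyloxy)-2,5,5,9-tetramethylcycloundeca-2,9-dien-1-yl 4-hydroxy-3-methoxybenzoate | COc1cc(C(=O)O[C@H]2C/C=C(\C)CCCC(C)(C)[C@H](OC(C)=O)/C=C\2C)ccc1O | target

## Step count and least certain steps

Total step count: 16. Longest linear sequence: 15 steps (steps 1 to 13, 15 and 16); step 14 is a one-step side branch.

**Step 7 (key step).** The most likely failures are deprotonation of the terminal alkyne C–H by 11 in competition with carbomagnesiation, and sluggish addition of the chelated alkenylmagnesium to the hindered aldehyde, so that simple protonation at C10 takes over. Copper-mediated methylation of the alkenyl bromide is a lesser risk. Fallback: the two bond formations are separated. From 10 the same carbomagnesiation is run and 13 is quenched with iodine to give (1Z,3S,5E)-6-bromo-1-iodo-2-methylhepta-1,5-dien-3-ol F1. A Nozaki–Hiyama–Kishi reaction of this iodide with 12 (CrCl2, catalytic NiCl2, DMSO) tolerates the free hydroxyl, should engage the C–I bond before the C–Br bond, and returns to the route at 14 (both C5 epimers, as before).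

**Step 11.** Oligomerisation or protodeboronation may outrun the closure, because the entropic and transannular cost of an 11-membered ring slows the intramolecular transmetalation and reductive elimination. Fallback: the ring is closed between two electrophiles instead. From 17, borane 18 is oxidised (NaBO3, THF–H2O) to (5R,6Z,8S,10E)-11-bromo-8-[(tert-butyldimethylsilyl)oxy]-4,4,7-trimethyldodeca-6,10-diene-1,5-diol F2. The primary hydroxyl is exchanged for iodide (I2, PPh3, imidazole) to give (5R,6Z,8S,10E)-11-bromo-8-[(tert-butyldimethylsilyl)oxy]-1-iodo-4,4,7-trimethyldodeca-6,10-dien-5-ol F3. A nickel-catalysed reductive coupling of the alkyl iodide with the alkenyl bromide (NiBr2(dme), 4,4'-di-tert-butyl-2,2'-bipyridine, zinc powder, DMA, high dilution) tolerates the free hydroxyl and rejoins the route at 19.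

**Step 10.** Face selectivity may be poor or opposite, because the ketone is flanked by two large groups (a quaternary carbon and a Z-substituted alkenyl group) and the catalyst may not tell them apart; Z to E isomerisation of the enone under Lewis acid is a second risk. Fallback: reagent control is given up for separation and recycling. From 16, Luche reduction (NaBH4, CeCl3·7H2O, MeOH, −78 °C) gives 17 together with (5S,6Z,8S,10E)-11-bromo-8-[(tert-butyldimethylsilyl)oxy]-4,4,7-trimethyldodeca-1,6,10-trien-5-ol F4. The two are separated by chromatography, F4 is returned to 16 under the conditions of step 9, and the route continues from 17.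

**Step 5 (with steps 2 to 4 leading to it).** The β,γ-alkene may migrate into conjugation, or the doubly activated C4 methylene may enolise, at the aldehyde or ynone stage or under the basic amido ruthenium catalyst. Fallback: the ynone is avoided and the enantiomers are separated enzymatically. From 7, K2CO3 in MeOH gives racemic (5E)-6-bromohept-5-en-1-yn-3-ol F5. Acetylation with vinyl acetate and immobilised Candida antarctica lipase B should, by the empirical size rule for secondary alcohols with ethynyl as the smaller group, acylate the S enantiomer to (3S,5E)-6-bromohept-5-en-1-yn-3-yl acetate F6. This is separated from the slower-reacting enantiomer and methanolysed (K2CO3, MeOH), rejoining the route at 10. Should the enzyme prefer the other enantiomer, the unreacted alcohol is 10 itself.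

**Step 15 (with step 13).** The acetyl group may migrate from O9 to the free C1 hydroxyl of 21 across the Z-ene-1,4-diol under the basic acylation conditions, which would scramble the two esters. Fallback: site selectivity is taken from sterics instead of from the order of deprotection. From 19, HF·pyridine gives (1R,2Z,4S,6E)-3,7,11,11-tetramethylcycloundeca-2,6-diene-1,4-diol F7. One equivalent of 24 (EDC·HCl, DMAP, −20 °C) should acylate the unhindered ring C1 hydroxyl to give (1S,2Z,4R,9E)-4-hydroxy-2,5,5,9-tetramethylcycloundeca-2,9-dien-1-yl 4-[(tert-butyldimethylsilyl)oxy]-3-methoxybenzoate F8. Acetylation of the neopentyl hydroxyl (Ac2O, DMAP) rejoins the route at 25.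

## Further compounds

F1 | step 7 | (1Z,3S,5E)-6-bromo-1-iodo-2-methylhepta-1,5-dien-3-ol | I/C=C(/C)[C@@H](O)C/C=C(\C)Br
F2 | step 11 | (5R,6Z,8S,10E)-11-bromo-8-[(tert-butyldimethylsilyl)oxy]-4,4,7-trimethyldodeca-6,10-diene-1,5-diol | OCCCC(C)(C)[C@H](O)/C=C(/C)[C@@H](O[Si](C)(C)C(C)(C)C)C/C=C(\C)Br
F3 | step 11 | (5R,6Z,8S,10E)-11-bromo-8-[(tert-butyldimethylsilyl)oxy]-1-iodo-4,4,7-trimethyldodeca-6,10-dien-5-ol | ICCCC(C)(C)[C@H](O)/C=C(/C)[C@@H](O[Si](C)(C)C(C)(C)C)C/C=C(\C)Br
F4 | step 10 | (5S,6Z,8S,10E)-11-bromo-8-[(tert-butyldimethylsilyl)oxy]-4,4,7-trimethyldodeca-1,6,10-trien-5-ol | C=CCC(C)(C)[C@@H](O)/C=C(/C)[C@@H](O[Si](C)(C)C(C)(C)C)C/C=C(\C)Br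
F5 | step 5 | rac-(5E)-6-bromohept-5-en-1-yn-3-ol | C#CC(O)C/C=C(\C)Br
F6 | step 5 | (3S,5E)-6-bromohept-5-en-1-yn-3-yl acetate | C#C[C@@H](OC(C)=O)C/C=C(\C)Br
F7 | step 15 | (1R,2Z,4S,6E)-3,7,11,11-tetramethylcycloundeca-2,6-diene-1,4-diol | O[C@H]1C/C=C(\C)CCCC(C)(C)[C@H](O)/C=C\1C
F8 | step 15 | (1S,2Z,4R,9E)-4-hydroxy-2,5,5,9-tetramethylcycloundeca-2,9-dien-1-yl 4-[(tert-butyldimethylsilyl)oxy]-3-methoxybenzoate | COc1cc(C(=O)O[C@H]2C/C=C(\C)CCCC(C)(C)[C@H](O)/C=C\2C)ccc1O[Si](C)(C)C(C)(C)C
A1 | alternative 1 | macrocyclic C6 phenyl sulfone (both C6 epimers) with C1 triethylsilyl and C9 tert-butyldimethylsilyl ethers, 1S,9R, E C3=C4, ring-Z C10=C11 | CC[Si](CC)(CC)O[C@H]1C/C=C(\C)CC(S(=O)(=O)c2ccccc2)CC(C)(C)[C@H](O[Si](C)(C)C(C)(C)C)/C=C\1C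
A2 | alternative 2 | 2,2-diisopropyl-1,3-dioxa-2-silacyclohept-5-ene with the Z C10=C11(CH3) alkene, 1R carbon bearing the (2E)-4-chloro-3-methylbut-2-enyl chain and 9R carbon bearing the 2-methyl-4-(phenylsulfonyl)butan-2-yl group | CC(C)[Si]1(C(C)C)O[C@H](C/C=C(\C)CCl)/C(C)=C\[C@H](C(C)(C)CCS(=O)(=O)c2ccccc2)O1
A3 | alternative 3 | macrocyclic bis-silyl ether, C1 triethylsilyl and C9 tert-butyldimethylsilyl, 1S,9R | CC[Si](CC)(CC)O[C@H]1C/C=C(\C)CCCC(C)(C)[C@H](O[Si](C)(C)C(C)(C)C)/C=C\1C
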